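The solid substrate goes in undissolved, and from the east and south-east runs we want to bracket what a third flask holds at 30 h.

in all of them: solid substrate 20 mM
- east: reagent 36 mM; run made earlier
- south-east: reagent 57 mM; run made earlier
- flask: reagent 26.0 mM; time 30 h

| run | time / h | target / % | solid product / % |
|---|---|---|---|
| east | 1.33 | 0.2 | 0 |
| east | 2.50 | 1.5 | 0.5 |
| east | 4.00 | 2.6 | 0.7 |
| east | 6.00 | 2.0 | 0.1 |
| east | 10.0 | 3.3 | 0 |
| east | 20.0 | 5.7 | 0 |
| south-east | 1.33 | 0.3 | 0 |
| south-east | 4.00 | 1.9 | 0 |
| south-east | 6.00 | 2.1 | 0.1 |
| south-east | 10.0 | 4.1 | 0.6 |
| south-east | 15.0 | 4.4 | 0 |
| south-east | 20.0 | 5.3 | 0 |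

(standard deviation of a reading: 0.5 percentage points)

- in percentages every species weighs as the solid substrate in it: one side product counts as two
- for target the solid product is counted in
- as a solid, counted per litre of solution: solid substrate, solid product
- what may be going on: solid substrate <-> dissolved substrate; dissolved substrate + reagent -> target; dissolved substrate + target -> side product; solid product <-> target; reagent -> decomposition product; target <-> isomer of the product
- at the start none of the solid substrate is in solution
- dissolved substrate means what is dissolved; the solid is not counted in it

* how much target and solid product together there is at 30 h, in percent of the solid substrate charged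
* concentration of dissolved substrate in solution at 30 h, in percent of saturation

The amount of reagent does not show in these readings: at 20.0 h the east run, with 36 mM, reads 5.7 % of target and the south-east run, with 57 mM, reads 5.3 %. So we average the two runs and count in mM: 0.740 mM of target at 10.0 h and 1.10 mM at 20.0 h.

For a rough floor, we let the target stop at the later reading, which is 5.50 % of this flask's charge, though this flask has less reagent than either run. For a ceiling we use the late rate, the mM of target gained per hour between those two readings, 0.0360 mM h⁻¹. The scattered readings bend, the first stretch giving more than the second, so if that goes on, the late rate held to 30 h overshoots. That gives 1.46 mM, or 7.30 %. No reading shows dissolved substrate, so we bracket no saturation.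

The forecast says 7.5 % and 20 %, on the ground that “the likely bottleneck is dissolution of the solid”. Its yield lies just above our ceiling.

The flask gives 6.48 %, above our floor and below our ceiling, and 5.05 % of saturation.

    solid substrate ⇌ dissolved substrate, rate k1*(cs1 - [dissolved substrate]) while solid is left; crystals form when [dissolved substrate] > cs1 (solubility = 2.30 mM, k = 0.00120 min⁻¹)
    dissolved substrate + reagent → target (k = 0.890 M⁻¹ min⁻¹)
    dissolved substrate + target → side product (k = 2.50 M⁻¹ min⁻¹)
    solid product ⇌ target, rate k4*(cs4 - [target]) while solid is left; crystals form when [target] > cs4 (solubility = 9.50 mM, k = 0.0270 min⁻¹)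
    reagent → decomposition product (k = 3.30 × 10⁻⁶ min⁻¹)
    target ⇌ isomer of the product (K = 2.60, k = 0.00420 min⁻¹)

The dissolution term holds no amount of solid, so for a neighbour flask charged with 80 mM of solid substrate we keep the bracket in mM and divide by the new charge. The floor becomes 1.38 %, and the late rate puts the ceiling at 1.82 %. That neighbour flask gives 1.62 %, which is 1.30 mM of target against 1.30 mM in the flask with 20 mM.

The data were generated by integration for an exercise; scatter was added.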